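At 2.5 min a percentage hides what a flask made, so I turned the readings at that time into amounts per litre.

| flask | solid substrate | remark | time |
|---|---|---|---|
| Friday's | 2.8 mM | run made earlier |  |
| Sunday's | 4.4 mM | run made earlier |  |
| flask | 2.0 mM |  | 2.5 min |

| Friday's: time / min | Friday's: target / % | Sunday's: time / min | Sunday's: target / % |
|---|---|---|---|
| 0.200 | 0.9 | 0.200 | 0.4 |
| 0.417 | 2.0 | 0.667 | 4.2 |
| 0.667 | 5.5 | 1.33 | 5.5 |
| 1.33 | 7.4 | 2.00 | 10.3 |
| 2.50 | 17.6 | 2.50 | 12.4 |

(readings scatter by 1 percentage point)

- as a solid, counted per litre of solution: solid substrate
- at the start none of the solid substrate is in solution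

- grey: doubling the solubility of the solid substrate, all else as stated
- red: doubling the dissolution coefficient of the solid substrate, all else as stated

* amount of target at 2.5 min, in percent of the solid substrate charged
* the change that raises the amount of target at 2.5 min, in percent of the solid substrate charged most ("none" if none brings more than 2 percentage points) (grey / red / none)
* amount of target at 2.5 min, in percent of the solid substrate charged, after grey

Friday's run gave 17.6% of 2.8 mM, which is 0.493 mM of target. Sunday's run gave 12.4% of 4.4 mM, which is 0.546 mM. Friday's amount on Sunday's charge reads 11.2%, a gap of 1.2 percentage points against a scatter of 1 point. The two amounts lay 0.0530 mM apart although the charges differed by 1.60 mM, so I judged that solid was still present in both runs and the percentages differed through their denominators.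

I carried one quantity: the output of target, 0.208 mM min⁻¹, the mean amount made per litre and minute. While solid is present, c(target) = output × time, which is zero order in the charge. For the flask, with 2.0 mM charged, I reckoned 0.520 mM, or 26.0%.

The forecast gave 25%, chose grey, and gave 48% after grey, holding that “the solution is held by undissolved solid”.

The flask gave 25.5%, close to the 26.0% from the output. Grey was the better change, at 13 points against 9.1 points for red, but it reached 38.2%, not 48%.

    starting material → intermediate A (k = 0.0950 s⁻¹)
    starting material → intermediate B (k = 0.130 s⁻¹)
    starting material → target (k = 0.0100 s⁻¹)
    target ⇌ intermediate B (K = 0.790, k = 0.0360 s⁻¹)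
    target ⇌ intermediate A (K = 0.650, k = 0.0560 s⁻¹)
    solid substrate ⇌ starting material, rate k6*(cs6 - [starting material]) while solid is left; crystals form when [starting material] > cs6 (solubility = 0.0820 mM, k = 0.210 s⁻¹)
    starting material + intermediate B → side product (k = 23.0 M⁻¹ s⁻¹)

The relaxation half-lives of target with intermediate A, 0.0813 min, and with intermediate B, 0.142 min, are short against 2.5 min . Left until 25.0 min, with solid substrate at 0%, the flask held target at 38.4%, which is less than the forecast's grey value.

Read at 4.0 min, the same flask gets 41.6% from the output. The computed flask gave 38.3%, with solid substrate at 0%.

Readings and results were generated by integration on assumed constants; the scatter is artificial.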